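(The data are simulated for substances that don't exist, noise included.)

The constants of the steps are hidden, but one combination of them can be read from the runs. Call it the exposure θ: k·c·∫[free catalyst]dt, where k is the rate constant of the left-handed step and c is the left-handed substrate charge. The catalyst-losing steps contain neither reagent nor substrate, and the catalyst and ligand charges are equal in Monday's run, Wednesday's run and the flask, so θ at a given time should carry over between the three.

| flask | left-handed substrate | right-handed substrate | reagent | free catalyst | added ligand | remark | time |
|---|---|---|---|---|---|---|---|
| Monday's | 0.10 M | 0.10 M | 0.84 equiv | 3.8 mol% | 4.4 mM | run made earlier |  |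
| Wednesday's | 0.10 M | 0.10 M | 1.3 equiv | 3.8 mol% | 4.4 mM | run made earlier |  |
| flask | 0.10 M | 0.10 M | 0.600 equiv | 3.8 mol% | 4.4 mM |  | 4.0 min |

| Monday's: time / min | Monday's: left-handed product / % | Wednesday's: time / min | Wednesday's: left-handed product / % |
|---|---|---|---|
| 0.167 | 3.7 | 0.333 | 7.9 |
| 0.333 | 4.0 | 0.667 | 10.2 |
| 0.667 | 7.3 | 1.00 | 12.5 |
| 1.00 | 8.5 | 1.33 | 14.6 |
| 1.33 | 9.0 | 1.50 | 13.2 |
| 2.00 | 9.4 | 2.00 | 15.0 |
| 2.50 | 10.3 | 2.50 | 16.3 |

(each reading ± 0.5 percentage points)

- free catalyst is single-handed; left-handed substrate and right-handed substrate are mirror images of each other, charged as a racemate, each of them at the stated concentration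
- candidate steps: reagent + free catalyst + left-handed substrate -> free catalyst + left-handed product; free catalyst + added ligand <-> idle complex; reagent + free catalyst + right-handed substrate -> free catalyst + right-handed product; 2 free catalyst -> spent catalyst

- amount of left-handed product in percent of the left-handed substrate and right-handed substrate together charged, at 25 s, 80 s, 2.5 min and 4.0 min

Take r as the reagent equivalents and u as twice the left-handed product fraction. The product then follows second-order kinetics on the clock θ, and neglecting reagent taken by the right-handed path gives θ = ln[(r−u)/(r(1−u))]/(r−1). At 2.50 min, Monday's reading gives 0.317 and Wednesday's gives 0.353. Their mean, 0.335, is the exposure carried to the flask, and inverting the formula at the flask's charge gives 7.91% at 2.5 min.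

The bracket comes from the scatter of one standard deviation, so its edges are estimates and not strict limits. Monday's reading minus one standard deviation gives θ = 0.297, hence a lower edge of 7.20% for the flask. Wednesday's reading plus one gives θ = 0.368, hence an upper edge of 8.52% for the flask.

The forecast gives 3.8%, 6.4%, 7.4% and 8.2%, its third value lying inside the bracket but below the central 7.91%, on this ground: “Catalyst behaviour should therefore carry over to the flask unchanged.”

The flask gives 4.12%, 6.77%, 8.27% and 9.37%, under these steps:

    reagent + free catalyst + left-handed substrate → free catalyst + left-handed product (k = 70.0 L² mol⁻² s⁻¹)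
    free catalyst + added ligand ⇌ idle complex, settled at all times (K = 390 L mol⁻¹)
    reagent + free catalyst + right-handed substrate → free catalyst + right-handed product (k = 7.10 L² mol⁻² s⁻¹)
    2 free catalyst → spent catalyst (k = 56.0 L mol⁻¹ s⁻¹)

Its value at 2.5 min corresponds to θ = 0.354, above the carried 0.335, and this exposure at Wednesday's charge gives 16.4% against the reading of 16.3%. In the flask at 4.00 min, the half-life of left-handed substrate by its step is 49 min, far longer than the 4.0 min elapsed, with free catalyst at 2.27% and spent catalyst at 94.0% of the catalyst charged. At 4.00 min the flask holds left-handed substrate at 81% of its charge and reagent at 65% of its charge.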